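**Assumptions (one line each)**
- Colpol has no stereocentres and is achiral. The only stereo-element is the cis (Z) C2=C3 alkene, which Step 10 sets.
- 3-Bromo-4-methoxyphenol (1) and 4-bromo-3,5-dihydroxybenzoic acid (6) are taken as commercially available.

## Retrosynthetic overview
1. Colpol is a Z-1,4-diarylbut-2-ene. The Z-alkene comes from Lindlar semihydrogenation of the 1,4-diarylbut-2-yne, and the phenols are carried as MOM ethers to the last step.
2. The skipped diarylalkyne is disconnected at both benzylic C–C(sp) bonds into two benzylic bromides and acetylene. These are joined by SN2 alkylation of lithium acetylide, twice, in sequence.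
3. Ring A bromide 5 comes from 3-bromo-4-methoxyphenol by ortho-formylation, MOM protection, reduction and Appel bromination. Ring B bromide 9 comes from 4-bromo-3,5-dihydroxybenzoic acid by MOM protection, reduction and Appel bromination.
4. Both aromatic rings come from commercial arenes, so no ring is constructed.

## Route

**Step 1**
Reactants: 1, 3-bromo-4-methoxyphenol
Product: 2, 4-bromo-2-hydroxy-5-methoxybenzaldehyde
Conditions: MgCl2, Et3N, (CH2O)n, MeCN, reflux
Reagents that add atoms: paraformaldehyde, (CH2O)n, SMILES C=O (supplies the CHO carbon)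
Why: Mg-phenoxide-directed ortho-formylation (Casnati–Skattebøl) goes to the less hindered ortho position (C6). The other ortho position, C2, is flanked by Br.

**Step 2**
Reactants: 2
Product: 3, 4-bromo-5-methoxy-2-(methoxymethoxy)benzaldehyde
Conditions: MOMCl, i-Pr2NEt, CH2Cl2, 0 °C to rt
Reagents that add atoms: MOMCl, ClCOC
Why: Williamson-type O-alkylation of the phenol gives the acid-labile MOM ether, which survives the later organometallic steps.

**Step 3**
Reactants: 3
Product: 4, [4-bromo-5-methoxy-2-(methoxymethoxy)phenyl]methanol
Conditions: NaBH4, MeOH, 0 °C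
Reagents that add atoms: none
Why: Chemoselective hydride reduction of the aldehyde; the aryl bromide and the ethers are untouched.

**Step 4**
Reactants: 4
Product: 5, 1-(bromomethyl)-4-bromo-5-methoxy-2-(methoxymethoxy)benzene
Conditions: CBr4, PPh3, CH2Cl2, 0 °C; use crude at once
Reagents that add atoms: CBr4, BrC(Br)(Br)Br
Why: Appel reaction converts the benzylic alcohol to the bromide under neutral conditions, which the MOM ether tolerates.

**Step 5**
Reactants: 6, 4-bromo-3,5-dihydroxybenzoic acid
Product: 7, methoxymethyl 4-bromo-3,5-bis(methoxymethoxy)benzoate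
Conditions: MOMCl (4 equiv), i-Pr2NEt, CH2Cl2, 0 °C to rt
Reagents that add atoms: MOMCl, ClCOC
Why: O-alkylation of both phenols and the carboxylate gives one fully protected, LiAlH4-reducible compound in a single step.

**Step 6**
Reactants: 7
Product: 8, [4-bromo-3,5-bis(methoxymethoxy)phenyl]methanol
Conditions: LiAlH4, THF, 0 °C
Reagents that add atoms: none
Why: Hydride reduction of the MOM ester to the primary alcohol; MOM ethers and the hindered aryl bromide survive at 0 °C.

**Step 7**
Reactants: 8
Product: 9, 2-bromo-5-(bromomethyl)-1,3-bis(methoxymethoxy)benzene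
Conditions: CBr4, PPh3, CH2Cl2, 0 °C
Reagents that add atoms: CBr4, BrC(Br)(Br)Br
Why: Appel bromination, as in Step 4.

**Step 8**
Reactants: 9 and 10 (lithium acetylide–ethylenediamine complex, 3 equiv)
Product: 11, 2-bromo-5-(prop-2-yn-1-yl)-1,3-bis(methoxymethoxy)benzene
Conditions: DMSO, rt
Reagents that add atoms: 10 supplies the HC≡C unit (already a listed reactant)
Why: SN2 alkylation of the acetylide at the benzylic bromide; excess acetylide suppresses dialkylation.

**Step 9**
Reactants: 11 and 5
Product: 12, 1,4-diarylbut-2-yne, COCOc1cc(Br)c(OC)cc1CC#CCc1cc(OCOC)c(Br)c(OCOC)c1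
Conditions: n-BuLi (0.95 equiv), THF, −78 °C; then 5 (1.3 equiv), DMPU, −78 °C to rt
Reagents that add atoms: none (n-BuLi only deprotonates)
Why: The terminal alkyne is deprotonated far faster than Br–Li exchange occurs. The lithium acetylide then undergoes SN2 alkylation with benzylic bromide 5, which joins the two halves.

**Step 10**
Reactants: 12
Product: 13, (Z)-1,4-diarylbut-2-ene (MOM-protected colpol)
Conditions: H2 (1 atm), Lindlar catalyst (Pd/CaCO3/Pb), quinoline, EtOAc, rt
Reagents that add atoms: none (H2 adds only hydrogen)
Why: Syn addition of H2 on the poisoned Pd surface gives the cis-alkene, which sets the Z geometry. The poison and quinoline prevent over-reduction and Ar–Br hydrogenolysis.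

**Step 11**
Reactants: 13
Product: 14, colpol
Conditions: 2 M HCl, MeOH/THF, 40 °C
Reagents that add atoms: none
Why: Acidolysis of the three MOM acetals releases the phenols. The aryl methyl ether, the aryl bromides and the isolated Z-alkene are stable to these mild conditions, and MeOH traps the released formaldehyde as dimethoxymethane.

## Final checks
- The target ring A is C1–CH2, 2-OH, 4-Br, 5-OMe. Compounds 2, 3, 4, 5, 11 and 12 all carry exactly this pattern.
- Ring B is 4-Br-3,5-diOH with the CH2 at C1, matching compounds 6 to 9, 11 and 12.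
- The alkene SMILES "C/C=C\C" in 13 and 14 matches the target's cis geometry.
- The C-atom count balances in Steps 8 and 9: CH2 + C≡C + CH2 gives the four-carbon bridge.
- No other stereocentres exist.

## Compound list
| No. | Name | SMILES | Role |
|---|---|---|---|
| 1 | 3-Bromo-4-methoxyphenol | COc1ccc(O)cc1Br | starting material |
| 2 | 4-Bromo-2-hydroxy-5-methoxybenzaldehyde | COc1cc(C=O)c(O)cc1Br | intermediate |
| 3 | 4-Bromo-5-methoxy-2-(MOMO)benzaldehyde | COCOc1cc(Br)c(OC)cc1C=O | intermediate |
| 4 | [4-Bromo-5-methoxy-2-(MOMO)phenyl]methanol | COCOc1cc(Br)c(OC)cc1CO | intermediate |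
| 5 | 1-(Bromomethyl)-4-bromo-5-methoxy-2-(MOMO)benzene | COCOc1cc(Br)c(OC)cc1CBr | intermediate |
| 6 | 4-Bromo-3,5-dihydroxybenzoic acid | OC(=O)c1cc(O)c(Br)c(O)c1 | starting material |
| 7 | MOM 4-bromo-3,5-bis(MOMO)benzoate | COCOC(=O)c1cc(OCOC)c(Br)c(OCOC)c1 | intermediate |
| 8 | [4-Bromo-3,5-bis(MOMO)phenyl]methanol | COCOc1cc(CO)cc(OCOC)c1Br | intermediate |
| 9 | 2-Bromo-5-(bromomethyl)-1,3-bis(MOMO)benzene | COCOc1cc(CBr)cc(OCOC)c1Br | intermediate |
| 10 | Lithium acetylide–ethylenediamine complex | [Li+].[C-]#C.NCCN | starting material |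
| 11 | 2-Bromo-5-propargyl-1,3-bis(MOMO)benzene | C#CCc1cc(OCOC)c(Br)c(OCOC)c1 | intermediate |
| 12 | Protected 1,4-diarylbut-2-yne | COCOc1cc(Br)c(OC)cc1CC#CCc1cc(OCOC)c(Br)c(OCOC)c1 | intermediate |
| 13 | Protected (Z)-1,4-diarylbut-2-ene | COCOc1cc(Br)c(OC)cc1C/C=C\Cc1cc(OCOC)c(Br)c(OCOC)c1 | intermediate |
| 14 | Colpol | COc1cc(C/C=C\Cc2cc(O)c(Br)c(O)c2)c(O)cc1Br | target |

**Total steps:** 11. **Longest linear sequence:** 7 (1→2→3→4→5→12→13→14 and 6→7→8→9→11→12→13→14 are equal in length).

## Three steps most likely to fail
1. **Step 9 (acetylide alkylation with the reactive ortho-oxygenated benzylic bromide 5).** It can give elimination, allene or propargyl isomerization, or low SN2 yield.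
   - Fallback: drop the alkyne route. Make the two allylarenes from 5 and 9 by Cu-catalysed vinylMgBr coupling, then join them by Z-selective Ru-catalysed cross-metathesis.
2. **Step 8 (monopropargylation of 9).** Over-alkylation, or base-induced isomerization of the propargylarene to an allene or aryl-propyne.
   - Fallback: Pd-catalysed Negishi coupling of the benzylzinc reagent from 9 with TIPS-C≡C-Br, then desilylation, which avoids strongly basic acetylide conditions.
3. **Step 10 (Lindlar reduction).** Ar–Br hydrogenolysis, over-reduction to the alkane, or E/Z leakage.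
   - Fallback: hydroboration of the alkyne with Cy2BH, then protonolysis with AcOH, which gives the Z-alkene by a non-Pd mechanism and leaves the aryl bromides untouched.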